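One mM per hour is the unit to count in here: a starting complex exchanges a ligand under held gas, and we want to know which recipe returns more of the complex with one exchanged per unit of scarce charge.

| flask | starting complex | gas | remark | time |
|---|---|---|---|---|
| midnight | 0.018 M (in portions, 2) | 1.2 mM (held) | run made earlier; portions every 4.0 h |  |
| dusk | 0.017 M (in portions, 2) | 1.2 mM (held) | run made earlier; portions every 4.0 h |  |
| winter | 0.023 M (in portions, 2) | 1.2 mM (held) | run made earlier; portions every 4.0 h |  |
| oak | 0.015 M | 1.2 mM | everything together at the start | 2.0 h |
| cedar | 0.021 M (in portions, 2) | 1.2 mM (held) | the portions of starting complex follow each other after 4.0 h, the first at the start | 8.0 h |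

- midnight (time / h: complex with one exchanged / %, starting complex / %): 0.667: 3.6, 46.8; 1.33: 7.2, 42.7; 2.50: 11.8, 37.1; 4.00: 13.2, 31.9; 8.00: 23.0, 68.0
- dusk (time / h: complex with one exchanged / %, starting complex / %): 0.667: 4.3, 46.3; 2.00: 9.5, 38.4; 4.00: 13.3, 31.6; 6.00: 20.8, 72.1; 8.00: 24.4, 65.7
- winter (time / h: complex with one exchanged / %, starting complex / %): 0.667: 2.6, 47.4; 1.33: 4.5, 43.9; 2.50: 10.0, 40.3; 4.00: 12.7, 35.4; 8.00: 20.6, 71.4

(readings scatter by 0.5 percentage points)

- at the start none of the gas is in solution

- the flask that ends with the higher amount of complex with one exchanged, in percent of the starting complex charged, or "neither" when 2 percentage points or less lies between them (oak / cedar / neither)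
- final complex with one exchanged, as a percentage of the starting complex charged, in oak
- final complex with one exchanged, as a percentage of the starting complex charged, in cedar

At 4.00 h, before the second portion, half the charge is in. What is then neither starting complex nor complex with one exchanged we take to have exchanged twice, so it counts as two exchanges. The exchange rate comes to 1.03 mM h⁻¹ in midnight, 0.999 mM h⁻¹ in dusk and 0.949 mM h⁻¹ in winter, the run with the largest charge. As the readings stand, this is zero order in starting complex. Their mean is our rule, for gas at 1.2 mM: r, the exchanges made per hour in mM over the first 4.00 h, 0.994 mM h⁻¹, a reading that carries the scatter.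

Turnovers per charged complex are then N = r t / c, with t the time and c the whole charge. Oak gets 0.133 and cedar 0.379, so oak turns over less than cedar. Not every exchange stays as the product we want. The share of exchanges sitting in complex with one exchanged is 84.3% at 2.50 h in midnight. At 8.00 h the three runs average 55.9%. We therefore reckon 11.2% for oak and 21.2% for cedar, and we charge cedar.

The forecast, a little above us on both, says 12.2% (10.5% to 14%) for oak, 21.5% (20.3% to 22.7%) for cedar and cedar as the higher, holding that “the rate is essentially zero-order in complex”.

The flasks give 13.1% in oak and 21.6% in cedar, so cedar ends higher.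

    starting complex + incoming ligand ⇌ leaving ligand + complex with one exchanged (K = 6.53, k = 0.331 M⁻¹ s⁻¹)
    complex with one exchanged + incoming ligand ⇌ leaving ligand + complex with two exchanged (K = 9.00, k = 0.208 M⁻¹ s⁻¹)
    incoming ligand ⇌ dormant form (K = 4.65, k = 4.49 × 10⁻⁶ s⁻¹)
    gas ⇌ incoming ligand, rate k4*(csat - [incoming ligand]) (kL = 2.89 × 10⁻⁴ s⁻¹)

In oak, the uptake of gas as incoming ligand ran evenly, with 51% of its turnover done by 1.00 h; at the end, at 2.00 h, leaving ligand stood at 2.21 mM against our 1.99 mM. In cedar, the second exchange ran beside the first, taking complex with two exchanged to 7.71% by 8.00 h, while leaving ligand came to 7.77 mM against our 7.95 mM. Oak read at 3.0 h counts 2.98 mM and holds 3.27 mM of leaving ligand.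

Readings and results are calculated for an exercise, noise included.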